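## Structural features

The target is a bicyclo[3.3.1]nonane. Ring B (C1–C2–C3–C4–C5–C9) is a 3-prenyl-1,3-dione held as its enol, a vinylogous acid O–C2=C3–C4=O. Ring C (C1–C9–C5–C6–C7–C8) is a cyclohexane bridged over ring B by the C9 ketone. Both bridgeheads are quaternary: C1 carries the (R)-2-methylbutanoyl group between three carbonyl-type carbons, and C5 carries a prenyl group. C1, C8 and C7 are contiguous stereocentres: C8 is quaternary with an axial methyl and an equatorial homoprenyl group, and C7 bears an exo (equatorial) prenyl group. C5 is locked to C1 by the bicycle, and a fifth stereocentre sits in the side chain α to a ketone. The fragile groups are the four trisubstituted alkenes, the non-enolisable β-tricarbonyl at C1 (retro-Claisen), the acid- and air-sensitive vinylogous acid, and the enolisable acyl stereocentre. The real difficulty is the crowded C1–C8–C7 region between two quaternary bridgeheads, made worse because the two alkyl groups on C8 differ little in size. The key step exploits the fact that C2 and C9, the oxygenated carbons flanking C1, are the enol ether carbons of a 1,5-dimethoxycyclohexa-1,4-diene. With C8 on C1, a carbenoid at C6 reaches C5 of the C9(OMe)=C5 enol ether, and the methoxy group on C9 then pushes open the transient C6–C9 bond so that C9 becomes the bridging ketone.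

## Logic of the disconnections

26 from 25. Only the O–CH3 bond of the C2 enol ether is cut. The methyl ether masks the vinylogous acid during the strongly basic bridgehead chemistry. The forward step must cleave a methyl ether without touching four alkenes, the tricarbonyl at C1 or the enolisable acyl stereocentre, so a neutral SN2 demethylation is needed.

25 from 22 and 24. The C1–C(acyl) bond is cut. This removes the side-chain stereocentre and the most crowded quaternary centre at once, and leaves a bridgehead C–H that is the only acidic position (α to C9=O and γ to the C4 carbonyl through C2=C3). The forward step needs a bridgehead carbanion that is acylated on carbon, and an acyl donor that does not racemise through a ketene.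

22 from 21. The C4=O bond is cut back to a CH2. Ring B then carries only the two oxygens that an enol-ether diene can deliver. The forward oxidation must choose the ring C4–H over the allylic positions of four side chains, above all the doubly allylic CH2 of the C3 prenyl group.

21 from 20, and 20 from 18 and 19. The C7–prenyl bond and the C6–S bond are cut. A C6=C7 vinyl sulfone lets the prenyl group arrive as a nucleophile on the open exo face, which sets C7, and the sulfone is then removed reductively. A radical at C7 is deliberately avoided: it is a hex-5-enyl radical with respect to the C8 homoprenyl alkene and would cyclise before any intermolecular allylation. The forward addition must transfer the prenyl group through its CH2 terminus and must spare the C9 ketone.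

18 from 17, and 17 from 16. The C7–O bond is cut. The β-keto sulfone of 16 enolises only toward C6, so O-triflation followed by hydride transfer from a palladium formate removes the oxygen and leaves the acceptor alkene. Both steps must tolerate the enol ether and the bridgehead C–H.

16 from 14 (key step). The C5–C6 bond is cut, which opens ring C and removes the stereocentres C1 and C5. The precursor is a C1-substituted 1,5-dimethoxycyclohexa-1,4-diene whose two enol ethers differ only by their relation to C8. Three changes are made to the bare diazoketone plan: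
- The diazo carbon carries a phenylsulfonyl group. This gives an acceptor/acceptor copper carbenoid with little tendency to insert into C–H bonds, it brings the substrate into the class for which copper–bisoxazoline catalysts give group-selective cyclopropanation, and the sulfone is reused in the C7 chemistry above.
- Water is supplied to turn the C9 oxocarbenium ion into the ketone, because the methyl group does not leave on its own.
- No correction of the structures flanking the key step was needed. The C8 descriptor changes between precursor and target only because the CIP priorities change.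

The forward step must select one of two diastereotopic enol ethers.

14 from 13, and 13 from 11 and 12. The C=N2 unit and the C6–C7 bond are cut. An ester and a sulfonyl carbanion are both stable under base, which the acid-labile bis(enol ether) requires. An acid chloride route to a diazoketone would generate HCl and is avoided.

11 from 9. The two ring C–H bonds at C1 and C4 are cut (dearomatisation). The Birch reduction must leave both methoxy groups on double bonds, must spare the isolated alkenes and the carboxylate, and must be worked up without acid.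

9 from 7 and 8. The C8–homoprenyl bond is cut. This is the only step that sets an absolute configuration by a reagent. The carboxylic acid enediolate has no E/Z isomers, which removes the geometry problem of a fully substituted enolate. The forward step must achieve face selection on a di-ortho-substituted aryl enediolate.

7 from 5 and 6. The aryl–C8 bond is cut. A palladium α-arylation joins the hindered position between the two methoxy groups to the propanoate carbon.

5 from 4, 4 from 2 and 3, and 2 from 1. The C–Br bond and the two aryl–prenyl bonds are cut. Bromination of 1 gives the 4,6-pattern, halogen–lithium exchange places both prenyl groups, and the remaining position between the methoxy groups is then the most acidic C–H.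

24 from 23. The C–Cl bond is cut. Activation must proceed without base so that the stereocentre survives.

## Other disconnections considered

Alternative 1: The cut is C1–C2 and C8–C11, where C11 is the first carbon of the future homoprenyl chain. In the forward direction, irradiation of cyclohexenone A1, which carries a dioxinone on a C5 acyl tether, would add the dioxinone alkene across C1=C8 to give cyclobutane A2. Retro-aldol opening would then release the C2 ketone.
- In its favour: all three ring B oxygens (C2, C4, C9) would be in place without any late C–H oxidation. On this point the alternative is better than the chosen plan, whose step 14 is its weakest operation. C1 and quaternary C8 would also be formed in one step under tether control.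
- Against it here: the excited enone has the C5 and C7 prenyl alkenes within reach for competing [2+2] addition. The dioxinone is itself a chromophore, and straight versus crossed addition and the face at C8 are open questions. After unzipping, C8 carries a CH2CO2H group that still has to be built into the homoprenyl chain, and C3 prenylation and C1 acylation remain.
- Comparison: structurally A2 holds both rings and the full oxygen pattern but an incomplete C8 substituent, whereas 16 holds every skeletal carbon except the acyl group but lacks one oxygen. Mechanistically, a triplet enone discriminates poorly between alkenes, while the electrophilic copper carbenoid is biased toward the enol ether. In step count the two plans should be similar, with the alternative longer after its key step.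

Alternative 2: The cut is C1–C9 and C3–C4. In the forward direction, keto malonate A3 would undergo a double Claisen condensation under base: C1 acylates one ester and C3 the other, giving trione A4 as its C3 enolate.
- In its favour: A4 already has both rings, all prenyl groups and all ring oxygens, so only O-methylation, C1 acylation and demethylation would remain. In endgame length it is better than the chosen plan, and it avoids both the C4 oxidation and the installation of C7 on the bicycle. Because Claisen condensations are reversible, the product with equatorial C7 and C8 substituents could be reached under thermodynamic control. This is at least equal to the kinetic exo argument of step 12.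
- Against it here: the vicinal C7/C8 pair, including the quaternary centre, must be built in an open chain, which is no easier than making 9 and adds C7. The first ring closure must pick one of two diastereotopic esters on C5 with only substrate bias. The first product has a non-enolisable quaternary β-dicarbonyl at C5 and is open to retro-Claisen cleavage, and the bridgehead C1 cannot be enolised once the second ring has closed.
- Comparison: the chosen plan places the C1/C5 decision under a chiral catalyst, the alternative under substrate and equilibrium control. If A3 were readily available the alternative would be the shorter route, but the burden moves into the synthesis of A3.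

Alternative 3: The cut is C5–C6 and C7–C8 of ring C. In the forward direction, (Z)-siloxydiene A5 and acryloyl oxazolidinone A6 would combine under a chiral copper Lewis acid to give cyclohexene A7.
- In its favour: C7 and quaternary C8 would be set in both relative and absolute sense in one catalytic step from achiral components. This is better than the chosen plan, which needs two separately risky operations for the same result (steps 5 and 12). The two-point-bound dienophile and the endo rule make the outcome well defined.
- Against it here: only ring C and two stereocentres are formed. Ring B, both quaternary bridgeheads and the oxygens at C2, C4 and C9 remain to be built, and the imide must be turned into a prenyl group. The diene must be geometrically pure and reacts through a fully substituted terminus.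
- Comparison: structurally A7 is much further from the target than 16. Mechanistically, a concerted catalyst-controlled cycloaddition is more predictable than a group-selective carbenoid addition. In step economy the alternative is clearly longer after its key step, the chosen plan somewhat longer before it.

Key step: step 9

Remarks on the chemistry:
- The target is written as one enol tautomer of the vinylogous acid, and the tautomers are one compound.
- Locants C1–C9 are the bicyclo[3.3.1]nonane locants used in the sections above.
- The antipode of the tetramine (step 5) is written as the one expected to be matched. Both antipodes are available if the sense is the reverse. The bisoxazoline (step 9) is also available as both antipodes, and whichever gives 16 is meant.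
- C6 of 16 and 20 is an epimer mixture of no consequence and is left undefined.

## Steps

Step 1
Reactants: 1 1,3-dimethoxybenzene
Product: 2 1,5-dibromo-2,4-dimethoxybenzene
Conditions: N-bromosuccinimide (2.1 equiv), MeCN, 0 °C to rt
Reagents that add atoms: N-bromosuccinimide, O=C1CCC(=O)N1Br
Why: Electrophilic aromatic bromination; each bromine enters para to one methoxy group and ortho to the other, and the hindered position between the methoxy groups stays free.

Step 2
Reactants: 2 1,5-dibromo-2,4-dimethoxybenzene; 3 1-bromo-3-methylbut-2-ene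
Product: 4 1,5-dimethoxy-2,4-bis(3-methylbut-2-en-1-yl)benzene
Conditions: t-BuLi (4.2 equiv), THF, −78 °C; CuBr·SMe2 (0.2 equiv); 3 (2.6 equiv), −78 to 0 °C
Reagents that add atoms: 1-bromo-3-methylbut-2-ene (3), CC(C)=CCBr
Why: Double bromine–lithium exchange (each aryllithium stabilised by an ortho methoxy group) followed by copper-catalysed SN2 allylation at the unhindered CH2 terminus of prenyl bromide.

Step 3
Reactants: 4 1,5-dimethoxy-2,4-bis(3-methylbut-2-en-1-yl)benzene
Product: 5 3-bromo-2,4-dimethoxy-1,5-bis(3-methylbut-2-en-1-yl)benzene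
Conditions: n-BuLi (1.2 equiv), THF, 0 °C; BrCl2C–CCl2Br (1.3 equiv), −78 °C to rt
Reagents that add atoms: 1,2-dibromo-1,1,2,2-tetrachloroethane, ClC(Cl)(Br)C(Cl)(Cl)Br
Why: Directed ortho-metalation at the C–H flanked by two methoxy groups, then electrophilic bromination with a positive-bromine donor that does not touch the alkenes.

Step 4
Reactants: 5 3-bromo-2,4-dimethoxy-1,5-bis(3-methylbut-2-en-1-yl)benzene; 6 propanoic acid
Product: 7 2-[2,6-dimethoxy-3,5-bis(3-methylbut-2-en-1-yl)phenyl]propanoic acid (racemic)
Conditions: 6 (1.3 equiv), Me3SiCl, LiN(SiMe3)2, THF, rt; then 5, Pd(dba)2 (5 mol %), P(t-Bu)3 (10 mol %), ZnF2 (0.5 equiv), DMF, 80 °C; aq. citric acid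
Reagents that add atoms: propanoic acid (6), CCC(=O)O
Why: Palladium-catalysed α-arylation of a carboxylic acid through its bis(silyl) ketene acetal, which hydrolyses back to the acid on work-up; the bulky electron-rich phosphine is the ligand class that couples di-ortho-substituted aryl bromides, and the prenyl groups are meta to palladium and cannot insert.

Step 5
Reactants: 7 2-[2,6-dimethoxy-3,5-bis(3-methylbut-2-en-1-yl)phenyl]propanoic acid (racemic); 8 5-bromo-2-methylpent-2-ene
Product: 9 (2S)-2-[2,6-dimethoxy-3,5-bis(3-methylbut-2-en-1-yl)phenyl]-2,6-dimethylhept-5-enoic acid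
Conditions: (R,R)-N,N'-bis(1-phenyl-2-piperidin-1-ylethyl)propane-1,3-diamine (1.05 equiv), n-BuLi (4.1 equiv), THF, 0 °C; then 8 (2 equiv), −78 to −40 °C; cold dilute HCl (amine recovered by extraction)
Reagents that add atoms: 5-bromo-2-methylpent-2-ene (8), CC(C)=CCCBr
Why: Enantioselective alkylation of a carboxylic acid enediolate inside a mixed aggregate with a chiral dilithium amide (a traceless auxiliary); the enediolate has no E/Z isomers, so C8 is set only by which face the primary bromide meets, and the existing stereocentre of 7 is erased on deprotonation so the racemate is a suitable substrate.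

Step 6
Reactants: 9 (2S)-2-[2,6-dimethoxy-3,5-bis(3-methylbut-2-en-1-yl)phenyl]-2,6-dimethylhept-5-enoic acid
Product: 11 methyl (2S)-2-[2,6-dimethoxy-3,5-bis(3-methylbut-2-en-1-yl)cyclohexa-2,5-dien-1-yl]-2,6-dimethylhept-5-enoate, via lithium carboxylate 10 (not isolated)
Conditions: Li (8 equiv), NH3(l)/THF, t-BuOH (3 equiv), −78 to −33 °C; solid NH4Cl; evaporate; MeI (5 equiv), DMF, rt
Reagents that add atoms: iodomethane, CI
Why: Birch reduction; the radical anion is protonated at the ring carbon between the methoxy groups and at the carbon para to it, so both methoxy groups end on double bonds, while the carboxylate and isolated trisubstituted alkenes are inert; methylation of the carboxylate avoids ever freeing an acid next to the bis(enol ether), and C8 is not touched.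

Step 7
Reactants: 11 methyl (2S)-2-[2,6-dimethoxy-3,5-bis(3-methylbut-2-en-1-yl)cyclohexa-2,5-dien-1-yl]-2,6-dimethylhept-5-enoate; 12 methyl phenyl sulfone
Product: 13 (3S)-3-[2,6-dimethoxy-3,5-bis(3-methylbut-2-en-1-yl)cyclohexa-2,5-dien-1-yl]-3,7-dimethyl-1-(phenylsulfonyl)oct-6-en-2-one
Conditions: 12 (2.5 equiv), n-BuLi (2.5 equiv), THF, −78 °C; then 11, −78 to 0 °C; aq. NH4Cl
Reagents that add atoms: methyl phenyl sulfone (12), CS(=O)(=O)c1ccccc1
Why: Claisen-type acylation of a sulfonyl carbanion by the ester, driven by deprotonation of the β-keto sulfone by the second equivalent; entirely basic, so the enol ethers survive, and no enolisable centre lies next to C8.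

Step 8
Reactants: 13 (3S)-3-[2,6-dimethoxy-3,5-bis(3-methylbut-2-en-1-yl)cyclohexa-2,5-dien-1-yl]-3,7-dimethyl-1-(phenylsulfonyl)oct-6-en-2-one
Product: 14 (3S)-1-diazo-3-[2,6-dimethoxy-3,5-bis(3-methylbut-2-en-1-yl)cyclohexa-2,5-dien-1-yl]-3,7-dimethyl-1-(phenylsulfonyl)oct-6-en-2-one
Conditions: 4-acetamidobenzenesulfonyl azide (1.2 equiv), Et3N, MeCN, 0 °C to rt
Reagents that add atoms: 4-acetamidobenzenesulfonyl azide, CC(=O)Nc1ccc(cc1)S(=O)(=O)N=[N+]=[N-]
Why: Regitz diazo transfer to the doubly activated methylene under mild amine base; nothing else in the molecule is acidic enough to react.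

Step 9
Reactants: 14 (3S)-1-diazo-3-[2,6-dimethoxy-3,5-bis(3-methylbut-2-en-1-yl)cyclohexa-2,5-dien-1-yl]-3,7-dimethyl-1-(phenylsulfonyl)oct-6-en-2-one
Product: 16 (1S,5R,8S)-2-methoxy-8-methyl-3,5-bis(3-methylbut-2-en-1-yl)-8-(4-methylpent-3-en-1-yl)-6-(phenylsulfonyl)bicyclo[3.3.1]non-2-ene-7,9-dione (C6 epimers), via alkoxy-acyl cyclopropane 15 (not isolated)
Conditions: [Cu(MeCN)4]PF6 (10 mol %), C2-symmetric 2,2'-(propane-2,2-diyl)bis(4-tert-butyl-4,5-dihydrooxazole) (12 mol %, enantiomer giving the (1S,5R,8S)-bicycle), toluene, 50 °C; then THF, 0.5 M aq. HCl, 0 °C, short contact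
Reagents that add atoms: water, O
Why: The monovalent copper–bisoxazoline complex turns 14 into an electrophilic keto-sulfonyl carbenoid at C6, which adds to the electron-rich enol ether C9(OMe)=C5 on the face carrying the C1–C8 tether to give cyclopropane 15; with the methoxy donor on C9 and two acceptors on C6 the C6–C9 bond ionises, water adds to the C9 oxocarbenium ion, methanol leaves and the C6 enol is protonated. The closest known reaction type is the catalytic asymmetric intramolecular cyclopropanation of α-diazo-β-keto sulfones by copper–bisoxazoline catalysts, including group-selective reactions of cyclohexa-2,5-dienyl substrates, followed by heterolytic opening of the alkoxy-acyl cyclopropane. The carbenoid first closes a five-membered ring through C6–C9 (a 5-exo addition fused to the cyclopropane); once that bond is cleaved only C5–C6 remains, so ring C is formed as a net 6-endo closure onto the distal enol ether carbon. C5 and C1 are fixed together by the choice of enol ether, because the tether forces delivery syn to C8; that choice is made by the chiral ligand, with C8 adding only a small bias. Since C8 is already a single enantiomer, the wrong choice gives a diastereomer that chromatography removes and not the enantiomer. The carbenoid must ignore three trisubstituted alkenes and the allylic C–H bonds of the homoprenyl chain, which the low C–H insertion tendency of an acceptor/acceptor copper carbenoid, the nucleophilicity of the enol ether and the five-membered tether should secure. The second enol ether must survive the opening, which is plausible because ionisation of the push–pull cyclopropane needs no C-protonation and should be much faster than hydrolysis of a tetrasubstituted enol ether in cold dilute acid.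

Step 10
Reactants: 16 (1S,5R,8S)-2-methoxy-8-methyl-3,5-bis(3-methylbut-2-en-1-yl)-8-(4-methylpent-3-en-1-yl)-6-(phenylsulfonyl)bicyclo[3.3.1]non-2-ene-7,9-dione
Product: 17 (1S,5R,8S)-2-methoxy-8-methyl-3,5-bis(3-methylbut-2-en-1-yl)-8-(4-methylpent-3-en-1-yl)-9-oxo-6-(phenylsulfonyl)bicyclo[3.3.1]nona-2,6-dien-7-yl trifluoromethanesulfonate
Conditions: NaH (1.1 equiv), THF, 0 °C; N-(5-chloropyridin-2-yl)-N-(trifluoromethylsulfonyl)trifluoromethanesulfonamide (1.2 equiv), 0 °C to rt
Reagents that add atoms: N-(5-chloropyridin-2-yl)-N-(trifluoromethylsulfonyl)trifluoromethanesulfonamide, O=S(=O)(N(c1ccc(Cl)cn1)S(=O)(=O)C(F)(F)F)C(F)(F)F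
Why: The β-keto sulfone is by far the most acidic site and can enolise only toward C6 (C8 is quaternary); O-sulfonylation of the stabilised enolate gives the enol triflate and removes the C6 stereocentre.

Step 11
Reactants: 17 (1S,5R,8S)-2-methoxy-8-methyl-3,5-bis(3-methylbut-2-en-1-yl)-8-(4-methylpent-3-en-1-yl)-9-oxo-6-(phenylsulfonyl)bicyclo[3.3.1]nona-2,6-dien-7-yl trifluoromethanesulfonate
Product: 18 (1S,5R,8S)-2-methoxy-8-methyl-3,5-bis(3-methylbut-2-en-1-yl)-8-(4-methylpent-3-en-1-yl)-6-(phenylsulfonyl)bicyclo[3.3.1]nona-2,6-dien-9-one
Conditions: Pd(OAc)2 (5 mol %), PPh3 (10 mol %), HCO2H (2 equiv), n-Bu3N (3 equiv), DMF, 60 °C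
Reagents that add atoms: none
Why: Palladium-catalysed formate reduction of a vinyl triflate (oxidative addition to zerovalent palladium, formate exchange, decarboxylation, C–H reductive elimination); it replaces the C7 oxygen by hydrogen without reducing any alkene and leaves the C6=C7 vinyl sulfone.

Step 12
Reactants: 18 (1S,5R,8S)-2-methoxy-8-methyl-3,5-bis(3-methylbut-2-en-1-yl)-8-(4-methylpent-3-en-1-yl)-6-(phenylsulfonyl)bicyclo[3.3.1]nona-2,6-dien-9-one; 19 (3-methylbut-2-en-1-yl)magnesium chloride
Product: 20 (1S,5R,7R,8S)-2-methoxy-8-methyl-3,5,7-tris(3-methylbut-2-en-1-yl)-8-(4-methylpent-3-en-1-yl)-6-(phenylsulfonyl)bicyclo[3.3.1]non-2-en-9-one (C6 epimers)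
Conditions: 19 (3 equiv), CuBr·SMe2 (1.5 equiv), THF/Me2S, −78 °C; then 18, −78 to −30 °C; aq. NH4Cl
Reagents that add atoms: (3-methylbut-2-en-1-yl)magnesium chloride (19), CC(C)=CC[Mg]Cl
Why: Conjugate addition of an allylic organocopper reagent to a cyclic vinyl sulfone; the reagent should approach C7 from the exo face (the side of the one-carbon C9 bridge), because the endo face is covered by ring B, which sets the exo prenyl group, and allylic copper reagents are expected to transfer through the unsubstituted CH2 terminus and to spare the hindered C9 ketone. No radical is formed at C7, so the homoprenyl alkene cannot be captured.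

Step 13
Reactants: 20 (1S,5R,7R,8S)-2-methoxy-8-methyl-3,5,7-tris(3-methylbut-2-en-1-yl)-8-(4-methylpent-3-en-1-yl)-6-(phenylsulfonyl)bicyclo[3.3.1]non-2-en-9-one
Product: 21 (1S,5R,7S,8R)-2-methoxy-8-methyl-3,5,7-tris(3-methylbut-2-en-1-yl)-8-(4-methylpent-3-en-1-yl)bicyclo[3.3.1]non-2-en-9-one
Conditions: Na(Hg) (6 % Na, 6 equiv), Na2HPO4, MeOH/THF, −20 °C
Reagents that add atoms: none
Why: Reductive desulfonylation by electron transfer (C–S cleavage, reduction of the C6 radical to the carbanion, protonation by methanol); the C6 radical has no alkene in a 5-exo position, the buffered cold medium spares the hindered C9 ketone, and C7 is not involved, so its configuration is kept (the descriptor changes only through CIP priorities).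

Step 14
Reactants: 21 (1S,5R,7S,8R)-2-methoxy-8-methyl-3,5,7-tris(3-methylbut-2-en-1-yl)-8-(4-methylpent-3-en-1-yl)bicyclo[3.3.1]non-2-en-9-one
Product: 22 (1S,5S,7S,8R)-2-methoxy-8-methyl-3,5,7-tris(3-methylbut-2-en-1-yl)-8-(4-methylpent-3-en-1-yl)bicyclo[3.3.1]non-2-ene-4,9-dione
Conditions: Pd(OH)2/C (10 mol %), t-BuOOH (5 equiv, in decane), K2CO3 (0.3 equiv), CH2Cl2, 0 °C to rt
Reagents that add atoms: tert-butyl hydroperoxide, CC(C)(C)OO
Why: Peroxide-based allylic oxidation; the tert-butylperoxyl radical removes the pseudo-axial C4–H, which is locked parallel to the enol ether π system and gives a methoxy-substituted allyl radical, and collapse of the C4 peroxide gives the vinylogous ester. The bridgehead C1–H cannot give a delocalised radical; the doubly allylic CH2 of the C3 prenyl group is the main competing site and is treated in the closing section.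

Step 15
Reactants: 23 (2R)-2-methylbutanoic acid
Product: 24 (2R)-2-methylbutanoyl chloride
Conditions: (COCl)2 (1.1 equiv), DMF (cat.), CH2Cl2, 0 °C to rt; used as a solution
Reagents that add atoms: oxalyl chloride, O=C(Cl)C(Cl)=O
Why: Activation through the chloroiminium salt without any base, so no ketene can form and the α-stereocentre is retained.

Step 16
Reactants: 22 (1S,5S,7S,8R)-2-methoxy-8-methyl-3,5,7-tris(3-methylbut-2-en-1-yl)-8-(4-methylpent-3-en-1-yl)bicyclo[3.3.1]non-2-ene-4,9-dione; 24 (2R)-2-methylbutanoyl chloride
Product: 25 (1S,5R,7S,8R)-2-methoxy-8-methyl-1-[(2R)-2-methylbutanoyl]-3,5,7-tris(3-methylbut-2-en-1-yl)-8-(4-methylpent-3-en-1-yl)bicyclo[3.3.1]non-2-ene-4,9-dione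
Conditions: lithium 2,2,6,6-tetramethylpiperidide (1.5 equiv), THF, −78 °C; then 24 (2 equiv), −78 °C; aq. NH4Cl
Reagents that add atoms: (2R)-2-methylbutanoyl chloride (24), CC[C@@H](C)C(Cl)=O
Why: Bridgehead lithiation and C-acylation, known for methoxy-enone bicyclo[3.3.1]nonanones; C1–H is the only proton both α to the C9 ketone and γ to the C4 carbonyl, lithium is held by the C2 methoxy and C9 oxygens, a bridgehead anion can only be acylated with retention, and the cold inverse quench limits ketene formation from 24.

Step 17
Reactants: 25 (1S,5R,7S,8R)-2-methoxy-8-methyl-1-[(2R)-2-methylbutanoyl]-3,5,7-tris(3-methylbut-2-en-1-yl)-8-(4-methylpent-3-en-1-yl)bicyclo[3.3.1]non-2-ene-4,9-dione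
Product: 26 (1S,5R,7S,8R)-2-hydroxy-8-methyl-1-[(2R)-2-methylbutanoyl]-3,5,7-tris(3-methylbut-2-en-1-yl)-8-(4-methylpent-3-en-1-yl)bicyclo[3.3.1]non-2-ene-4,9-dione (target)
Conditions: LiCl (10 equiv), DMSO, 120 °C, argon; then pH 5 buffer, 0 °C
Reagents that add atoms: none
Why: Krapcho-type SN2 demethylation of the vinylogous methyl ester by chloride in a neutral medium, which avoids hydroxide (retro-Claisen at C1) and acid (prenyl cyclisation); the product is a weakly basic enolate, so enolisation of the side-chain stereocentre should be slow, and the time at 120 °C is kept short for that reason.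

## Compound list

1 | 1,3-dimethoxybenzene | COc1cccc(OC)c1 | starting material
2 | 1,5-dibromo-2,4-dimethoxybenzene | COc1cc(OC)c(Br)cc1Br | intermediate
3 | 1-bromo-3-methylbut-2-ene | CC(C)=CCBr | starting material
4 | 1,5-dimethoxy-2,4-bis(3-methylbut-2-en-1-yl)benzene | COc1cc(OC)c(CC=C(C)C)cc1CC=C(C)C | intermediate
5 | 3-bromo-2,4-dimethoxy-1,5-bis(3-methylbut-2-en-1-yl)benzene | COc1c(CC=C(C)C)cc(CC=C(C)C)c(OC)c1Br | intermediate
6 | propanoic acid | CCC(=O)O | starting material
7 | 2-[2,6-dimethoxy-3,5-bis(3-methylbut-2-en-1-yl)phenyl]propanoic acid (racemic) | CC(C(=O)O)c1c(OC)c(CC=C(C)C)cc(CC=C(C)C)c1OC | intermediate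
8 | 5-bromo-2-methylpent-2-ene | CC(C)=CCCBr | starting material
9 | (2S)-2-[2,6-dimethoxy-3,5-bis(3-methylbut-2-en-1-yl)phenyl]-2,6-dimethylhept-5-enoic acid | OC(=O)[C@@](C)(CCC=C(C)C)c1c(OC)c(CC=C(C)C)cc(CC=C(C)C)c1OC | intermediate
10 | lithium (2S)-2-[2,6-dimethoxy-3,5-bis(3-methylbut-2-en-1-yl)cyclohexa-2,5-dien-1-yl]-2,6-dimethylhept-5-enoate | [Li+].[O-]C(=O)[C@@](C)(CCC=C(C)C)C1C(OC)=C(CC=C(C)C)CC(CC=C(C)C)=C1OC | intermediate (not isolated)
11 | methyl (2S)-2-[2,6-dimethoxy-3,5-bis(3-methylbut-2-en-1-yl)cyclohexa-2,5-dien-1-yl]-2,6-dimethylhept-5-enoate | COC(=O)[C@@](C)(CCC=C(C)C)C1C(OC)=C(CC=C(C)C)CC(CC=C(C)C)=C1OC | intermediate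
12 | methyl phenyl sulfone | CS(=O)(=O)c1ccccc1 | starting material
13 | (3S)-3-[2,6-dimethoxy-3,5-bis(3-methylbut-2-en-1-yl)cyclohexa-2,5-dien-1-yl]-3,7-dimethyl-1-(phenylsulfonyl)oct-6-en-2-one | O=C(CS(=O)(=O)c1ccccc1)[C@@](C)(CCC=C(C)C)C1C(OC)=C(CC=C(C)C)CC(CC=C(C)C)=C1OC | intermediate
14 | (3S)-1-diazo-3-[2,6-dimethoxy-3,5-bis(3-methylbut-2-en-1-yl)cyclohexa-2,5-dien-1-yl]-3,7-dimethyl-1-(phenylsulfonyl)oct-6-en-2-one | [N-]=[N+]=C(C(=O)[C@@](C)(CCC=C(C)C)C1C(OC)=C(CC=C(C)C)CC(CC=C(C)C)=C1OC)S(=O)(=O)c1ccccc1 | intermediate
15 | alkoxy-acyl cyclopropane: tricyclo[4.4.0.0(5,7)]dec-2-en-8-one with C6 bonded to C5, C9 and C7, methoxy on C9 and C2, phenylsulfonyl on C6, prenyl on C3 and C5, C8 methyl and homoprenyl | COC1=C(CC=C(C)C)C[C@]2(CC=C(C)C)[C@](OC)([C@H]1[C@](C)(CCC=C(C)C)C3=O)[C@@]23S(=O)(=O)c1ccccc1 | intermediate (not isolated)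
16 | (1S,5R,8S)-2-methoxy-8-methyl-3,5-bis(3-methylbut-2-en-1-yl)-8-(4-methylpent-3-en-1-yl)-6-(phenylsulfonyl)bicyclo[3.3.1]non-2-ene-7,9-dione (C6 undefined) | [C@H]12C(=O)[C@](CC=C(C)C)(C(S(=O)(=O)c3ccccc3)C(=O)[C@@]1(C)CCC=C(C)C)CC(CC=C(C)C)=C2OC | intermediate
17 | (1S,5R,8S)-2-methoxy-8-methyl-3,5-bis(3-methylbut-2-en-1-yl)-8-(4-methylpent-3-en-1-yl)-9-oxo-6-(phenylsulfonyl)bicyclo[3.3.1]nona-2,6-dien-7-yl trifluoromethanesulfonate | [C@H]12C(=O)[C@](CC=C(C)C)(C(S(=O)(=O)c3ccccc3)=C(OS(=O)(=O)C(F)(F)F)[C@@]1(C)CCC=C(C)C)CC(CC=C(C)C)=C2OC | intermediate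
18 | (1S,5R,8S)-2-methoxy-8-methyl-3,5-bis(3-methylbut-2-en-1-yl)-8-(4-methylpent-3-en-1-yl)-6-(phenylsulfonyl)bicyclo[3.3.1]nona-2,6-dien-9-one | [C@H]12C(=O)[C@](CC=C(C)C)(C(S(=O)(=O)c3ccccc3)=C[C@@]1(C)CCC=C(C)C)CC(CC=C(C)C)=C2OC | intermediate
19 | (3-methylbut-2-en-1-yl)magnesium chloride (THF solution) | CC(C)=CC[Mg]Cl | starting material
20 | (1S,5R,7R,8S)-2-methoxy-8-methyl-3,5,7-tris(3-methylbut-2-en-1-yl)-8-(4-methylpent-3-en-1-yl)-6-(phenylsulfonyl)bicyclo[3.3.1]non-2-en-9-one (C6 undefined, C7 prenyl exo) | [C@H]12C(=O)[C@](CC=C(C)C)(C(S(=O)(=O)c3ccccc3)[C@H](CC=C(C)C)[C@@]1(C)CCC=C(C)C)CC(CC=C(C)C)=C2OC | intermediate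
21 | (1S,5R,7S,8R)-2-methoxy-8-methyl-3,5,7-tris(3-methylbut-2-en-1-yl)-8-(4-methylpent-3-en-1-yl)bicyclo[3.3.1]non-2-en-9-one | [C@H]12C(=O)[C@](CC=C(C)C)(C[C@H](CC=C(C)C)[C@@]1(C)CCC=C(C)C)CC(CC=C(C)C)=C2OC | intermediate
22 | (1S,5S,7S,8R)-2-methoxy-8-methyl-3,5,7-tris(3-methylbut-2-en-1-yl)-8-(4-methylpent-3-en-1-yl)bicyclo[3.3.1]non-2-ene-4,9-dione | [C@H]12C(=O)[C@](CC=C(C)C)(C[C@H](CC=C(C)C)[C@@]1(C)CCC=C(C)C)C(=O)C(CC=C(C)C)=C2OC | intermediate
23 | (2R)-2-methylbutanoic acid | CC[C@@H](C)C(=O)O | starting material
24 | (2R)-2-methylbutanoyl chloride | CC[C@@H](C)C(Cl)=O | intermediate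
25 | (1S,5R,7S,8R)-2-methoxy-8-methyl-1-[(2R)-2-methylbutanoyl]-3,5,7-tris(3-methylbut-2-en-1-yl)-8-(4-methylpent-3-en-1-yl)bicyclo[3.3.1]non-2-ene-4,9-dione | CC[C@@H](C)C(=O)[C@]12C(=O)[C@](CC=C(C)C)(C[C@H](CC=C(C)C)[C@@]1(C)CCC=C(C)C)C(=O)C(CC=C(C)C)=C2OC | intermediate
26 | (1S,5R,7S,8R)-2-hydroxy-8-methyl-1-[(2R)-2-methylbutanoyl]-3,5,7-tris(3-methylbut-2-en-1-yl)-8-(4-methylpent-3-en-1-yl)bicyclo[3.3.1]non-2-ene-4,9-dione | CC[C@@H](C)C(=O)[C@]12C(=O)[C@](CC=C(C)C)(C[C@H](CC=C(C)C)[C@@]1(C)CCC=C(C)C)C(=O)C(CC=C(C)C)=C2O | target

## Step count and least certain steps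

Total step count: 17. Longest linear sequence: 16 (steps 1–14, 16 and 17); step 15 is a one-step side branch.

Step 9 (key step). The most likely failure is poor discrimination between the two diastereotopic enol ethers, because the C8 centre and the ligand may be mismatched and the substrate bias is small. Addition of the carbenoid to the homoprenyl alkene and hydrolysis of the second enol ether during the opening are secondary losses.

Fallback: set C8 afterwards on the bicycle. The fallback sets out from 5 and returns at 16.
- Arylation of acetic acid with 5 under the conditions of step 4 gives [2,6-dimethoxy-3,5-bis(3-methylbut-2-en-1-yl)phenyl]acetic acid F1.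
- Dianion alkylation with 8 (LiN(i-Pr)2, 2.2 equiv) gives racemic 2-aryl-6-methylhept-5-enoic acid F2.
- Birch reduction and methylation as in step 6 give diene ester F3.
- Sulfone acylation as in step 7 gives keto sulfone F4, and diazo transfer as in step 8 gives diazo keto sulfone F5.
- The copper–bisoxazoline reaction of step 9, with the ligand enantiomer that leads to (1S,5R)-F7, now selects between the enol ethers of a substrate whose C8 is epimerisable. It passes through cyclopropane F6 to the C8-H bicyclic keto sulfone F7.
- The dianion of F7 (NaH, then n-BuLi) is methylated with MeI at C8. Attack from the exo face, away from ring B, should place the methyl group axial and give 16.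

Step 5. The most likely failure is insufficient face selection in the alkylation, because the two ortho methoxy groups can bind lithium and disturb the mixed aggregate, and the unactivated bromide reacts slowly at low temperature.

Fallback: classical resolution. It sets out from 7 and returns at 9. Alkylation of the dianion of 7 (LiN(i-Pr)2, 2.2 equiv, then 8) gives the racemic quaternary acid F8. Crystallisation with 1-phenylethylamine (whichever enantiomer gives the less soluble salt of the wanted acid) gives the diastereomerically pure salt F9, and acidification returns 9.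

Step 12. The most likely failures are transfer of the prenyl group through its substituted terminus (a 1,1-dimethylallyl group at C7) and slow addition at the neopentyl-like C7. Attack on the endo face is less likely.

Fallback: separate C–C bond formation from the alkene substitution pattern. It sets out from 18 and returns at 20. Allylmagnesium bromide with CuBr·SMe2 gives the 7-allyl sulfone F10, which has no regiochemical ambiguity. Cross-metathesis with 2-methylbut-2-ene and the second-generation Grubbs catalyst then converts the allyl group into the prenyl group of 20. The other trisubstituted alkenes undergo only degenerate exchange.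

Step 14. The most likely failure is hydrogen abstraction at the doubly allylic CH2 of the C3 prenyl group in place of C4–H. That C–H bond is weaker, and oxidation there destroys the side chain. This is the weakest point of the endgame.

Fallback: bring the C4 oxygen in by polar chemistry through an enone. It sets out from 21 and returns at 22.
- Hydrolysis of the enol ether (aqueous oxalic acid, THF) gives the 2,9-dione F11.
- Dehydrogenation with 2-iodoxybenzoic acid gives the endocyclic C3=C4 enone F12. Formation of the exocyclic alkylidene isomer is the process to watch.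
- Weitz–Scheffer epoxidation (t-BuOOH, DBU) gives epoxy ketone F13.
- Isomerisation with Pd(PPh3)4 and 1,2-bis(diphenylphosphino)ethane gives the cyclic 1,3-dione F14.
- O-Methylation with trimethylsilyldiazomethane returns 22. The regioisomeric methyl ether converges on 26 through steps 16 and 17 as well.

Step 16. The most likely failures are deprotonation of 24 to a ketene by the bridgehead anion or the amide base, which would erode the (R) centre, and slow acylation at the hindered C1.

Fallback: add an aldehyde and oxidise. It sets out from 22 and 23 and returns at 25. Reduction of 23 (LiAlH4) gives (2R)-2-methylbutan-1-ol F15. Oxidation with TEMPO and PhI(OAc)2 gives (2R)-2-methylbutanal F16, which is used at once. Addition of lithiated 22 at −78 °C gives carbinol F17 as a mixture at the carbinol carbon, and Dess–Martin oxidation gives 25.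

If step 17 erodes the side-chain centre, the two C2' epimers are diastereomers and can be separated.

## Further compounds

F1 | step 9 | [2,6-dimethoxy-3,5-bis(3-methylbut-2-en-1-yl)phenyl]acetic acid | OC(=O)Cc1c(OC)c(CC=C(C)C)cc(CC=C(C)C)c1OC
F2 | step 9 | 2-[2,6-dimethoxy-3,5-bis(3-methylbut-2-en-1-yl)phenyl]-6-methylhept-5-enoic acid (racemic) | OC(=O)C(CCC=C(C)C)c1c(OC)c(CC=C(C)C)cc(CC=C(C)C)c1OC
F3 | step 9 | methyl 2-[2,6-dimethoxy-3,5-bis(3-methylbut-2-en-1-yl)cyclohexa-2,5-dien-1-yl]-6-methylhept-5-enoate (racemic) | COC(=O)C(CCC=C(C)C)C1C(OC)=C(CC=C(C)C)CC(CC=C(C)C)=C1OC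
F4 | step 9 | 3-[2,6-dimethoxy-3,5-bis(3-methylbut-2-en-1-yl)cyclohexa-2,5-dien-1-yl]-7-methyl-1-(phenylsulfonyl)oct-6-en-2-one | O=C(CS(=O)(=O)c1ccccc1)C(CCC=C(C)C)C1C(OC)=C(CC=C(C)C)CC(CC=C(C)C)=C1OC
F5 | step 9 | 1-diazo-3-[2,6-dimethoxy-3,5-bis(3-methylbut-2-en-1-yl)cyclohexa-2,5-dien-1-yl]-7-methyl-1-(phenylsulfonyl)oct-6-en-2-one | [N-]=[N+]=C(C(=O)C(CCC=C(C)C)C1C(OC)=C(CC=C(C)C)CC(CC=C(C)C)=C1OC)S(=O)(=O)c1ccccc1
F6 | step 9 | C8-H analogue of cyclopropane 15 (C8 undefined) | COC1=C(CC=C(C)C)C[C@]2(CC=C(C)C)[C@](OC)([C@H]1C(CCC=C(C)C)C3=O)[C@@]23S(=O)(=O)c1ccccc1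
F7 | step 9 | (1S,5R)-2-methoxy-3,5-bis(3-methylbut-2-en-1-yl)-8-(4-methylpent-3-en-1-yl)-6-(phenylsulfonyl)bicyclo[3.3.1]non-2-ene-7,9-dione (C6 and C8 undefined) | [C@H]12C(=O)[C@](CC=C(C)C)(C(S(=O)(=O)c3ccccc3)C(=O)C1CCC=C(C)C)CC(CC=C(C)C)=C2OC
F8 | step 5 | 2-[2,6-dimethoxy-3,5-bis(3-methylbut-2-en-1-yl)phenyl]-2,6-dimethylhept-5-enoic acid (racemic) | OC(=O)C(C)(CCC=C(C)C)c1c(OC)c(CC=C(C)C)cc(CC=C(C)C)c1OC
F9 | step 5 | 1-phenylethylammonium (2S)-2-[2,6-dimethoxy-3,5-bis(3-methylbut-2-en-1-yl)phenyl]-2,6-dimethylhept-5-enoate (one diastereomer; the SMILES omits the configuration of the amine) | [O-]C(=O)[C@@](C)(CCC=C(C)C)c1c(OC)c(CC=C(C)C)cc(CC=C(C)C)c1OC.CC([NH3+])c1ccccc1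
F10 | step 12 | (1S,5R,7R,8S)-2-methoxy-8-methyl-3,5-bis(3-methylbut-2-en-1-yl)-8-(4-methylpent-3-en-1-yl)-6-(phenylsulfonyl)-7-(prop-2-en-1-yl)bicyclo[3.3.1]non-2-en-9-one (C6 undefined) | [C@H]12C(=O)[C@](CC=C(C)C)(C(S(=O)(=O)c3ccccc3)[C@H](CC=C)[C@@]1(C)CCC=C(C)C)CC(CC=C(C)C)=C2OC
F11 | step 14 | (1S,5R,7S,8R)-8-methyl-3,5,7-tris(3-methylbut-2-en-1-yl)-8-(4-methylpent-3-en-1-yl)bicyclo[3.3.1]nonane-2,9-dione (C3 undefined) | [C@H]12C(=O)[C@](CC=C(C)C)(C[C@H](CC=C(C)C)[C@@]1(C)CCC=C(C)C)CC(CC=C(C)C)C2=O
F12 | step 14 | (1S,5R,7S,8R)-8-methyl-3,5,7-tris(3-methylbut-2-en-1-yl)-8-(4-methylpent-3-en-1-yl)bicyclo[3.3.1]non-3-ene-2,9-dione | [C@H]12C(=O)[C@](CC=C(C)C)(C[C@H](CC=C(C)C)[C@@]1(C)CCC=C(C)C)C=C(CC=C(C)C)C2=O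
F13 | step 14 | 3,4-epoxide of F12 (epoxide face undefined) | [C@H]12C(=O)[C@](CC=C(C)C)(C[C@H](CC=C(C)C)[C@@]1(C)CCC=C(C)C)C3OC3(CC=C(C)C)C2=O
F14 | step 14 | (1S,5S,7S,8R)-2-hydroxy-8-methyl-3,5,7-tris(3-methylbut-2-en-1-yl)-8-(4-methylpent-3-en-1-yl)bicyclo[3.3.1]non-2-ene-4,9-dione | [C@H]12C(=O)[C@](CC=C(C)C)(C[C@H](CC=C(C)C)[C@@]1(C)CCC=C(C)C)C(=O)C(CC=C(C)C)=C2O
F15 | step 16 | (2R)-2-methylbutan-1-ol | CC[C@@H](C)CO
F16 | step 16 | (2R)-2-methylbutanal | CC[C@@H](C)C=O
F17 | step 16 | (1R,5R,7S,8R)-1-[(2R)-1-hydroxy-2-methylbutyl]-2-methoxy-8-methyl-3,5,7-tris(3-methylbut-2-en-1-yl)-8-(4-methylpent-3-en-1-yl)bicyclo[3.3.1]non-2-ene-4,9-dione (carbinol carbon undefined) | CC[C@@H](C)C(O)[C@]12C(=O)[C@](CC=C(C)C)(C[C@H](CC=C(C)C)[C@@]1(C)CCC=C(C)C)C(=O)C(CC=C(C)C)=C2OC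
A1 | alternative 1 | 6-{2-oxo-2-[(1R,5S)-4-methyl-1,5-bis(3-methylbut-2-en-1-yl)-2-oxocyclohex-3-en-1-yl]ethyl}-2,2-dimethyl-4H-1,3-dioxin-4-one (photosubstrate, stereocentres as in the SMILES) | O=C1C=C(C)[C@@H](CC=C(C)C)C[C@]1(CC=C(C)C)C(=O)CC1=CC(=O)OC(C)(C)O1
A2 | alternative 1 | cyclobutane photoadduct containing rings B and C | [C@H]12C(=O)[C@](CC=C(C)C)(C[C@H](CC=C(C)C)[C@@]1(C)[C@@H]3C(=O)OC(C)(C)O[C@]23C4)C4=O
A3 | alternative 2 | dimethyl 2-(3-methylbut-2-en-1-yl)-2-[(2S,3S)-3-methyl-2-(3-methylbut-2-en-1-yl)-3-(4-methylpent-3-en-1-yl)-5-oxo-9-methyldec-8-en-1-yl]propanedioate (keto malonate, stereocentres as in the SMILES) | COC(=O)C(CC=C(C)C)(C[C@H](CC=C(C)C)[C@@](C)(CCC=C(C)C)CC(=O)CCC=C(C)C)C(=O)OC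
A4 | alternative 2 | C1-unsubstituted bicyclo[3.3.1]nonane trione, enol form | [C@H]12C(=O)[C@](CC=C(C)C)(C[C@H](CC=C(C)C)[C@@]1(C)CCC=C(C)C)C(=O)C(CC=C(C)C)=C2O
A5 | alternative 3 | (Z)-4,8-dimethyl-2-[tri(propan-2-yl)silyloxy]nona-1,3,7-triene | C=C(O[Si](C(C)C)(C(C)C)C(C)C)/C=C(\CCC=C(C)C)C
A6 | alternative 3 | 3-(prop-2-enoyl)-1,3-oxazolidin-2-one | C=CC(=O)N1CCOC1=O
A7 | alternative 3 | ring C silyl enol ether with the C7 imide and quaternary C8 | O=C1OCCN1C(=O)[C@H]1CCC(O[Si](C(C)C)(C(C)C)C(C)C)=C[C@]1(C)CCC=C(C)C
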